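**Retrosynthetic overview**

- The target is two fully substituted phloroglucinol rings joined by one CH2. Ring A is numbered C1 (butyryl), C2 (OH), C3 (Me), C4 (OMe), C5 (CH2 bridge), C6 (OH); ring B carries acetyl, methyl and three OH.
- The route rests on one feature of ring A: the C3 methyl and the C4 methoxy are neighbours, which is the substituted carbon pair of 1-methoxypropyne. The C4 oxygen is the only methylated one of six, so it is brought in as an ether and never made by selective O-methylation.
- Key disconnection: ring A is cut at C2–C3 and C4–C5 into 1-methoxypropyne and a 3-benzyloxy-2-(ring B-methyl)cyclobutenone (cyclobutenone–ynol ether benzannulation). C1 arrives as CH and is butyrylated afterwards.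
- The cyclobutenone goes back to the 2-substituted cyclobutane-1,3-dione, made from the ketene of a ring B propanoic acid and ethoxyacetylene. The acid comes from a ring B aldehyde and Meldrum's acid, and the aldehyde from 2-methylphloroglucinol.
- Ring order: ring B is bought as the arene and substituted first, the four-membered ring is built on its side chain, ring A is formed from it, then C1 acylation and global debenzylation.

Key step: step 9

Remark: the ethoxycyclobutenone of step 5 and two transient intermediates (steps 2 and 9) each carry one stereocentre and are racemic; the target has none, so no step needs stereocontrol.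

**Route**

Step 1
Reactants: 1 2-methylphloroglucinol
Product: 2 1-(2,4,6-trihydroxy-3-methylphenyl)ethan-1-one
Conditions: AcCl, AlCl3, PhNO2/CH2Cl2, 0 °C to rt; aq. HCl
Reagents that add atoms: acetyl chloride, CC(=O)Cl
Why: Friedel–Crafts C-acylation of the electron-rich triol at one of its two equivalent free carbons, the new acyl group slowing a second acylation.

Step 2
Reactants: 2 1-(2,4,6-trihydroxy-3-methylphenyl)ethan-1-one
Product: 4 3-acetyl-2,4,6-trihydroxy-5-methylbenzaldehyde, via chloro(methoxy)methyl arene 3 (not isolated)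
Conditions: Cl2CHOMe, TiCl4, CH2Cl2, 0 °C to rt; aq. HCl
Reagents that add atoms: dichloromethyl methyl ether, COC(Cl)Cl; water, O
Why: Rieche formylation at the single remaining ring carbon, which lies between two hydroxyls, followed by hydrolysis of the α-chloro ether on work-up.

Step 3
Reactants: 4 3-acetyl-2,4,6-trihydroxy-5-methylbenzaldehyde
Product: 5 3-acetyl-2,4,6-tris(benzyloxy)-5-methylbenzaldehyde
Conditions: BnBr, K2CO3, DMF, 60 °C
Reagents that add atoms: benzyl bromide, BrCc1ccccc1
Why: Williamson etherification of the three phenoxides in a dipolar aprotic solvent, which favours O- over dearomatising C-alkylation, with heating to overcome hydrogen bonding to the two carbonyl groups.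

Step 4
Reactants: 5 3-acetyl-2,4,6-tris(benzyloxy)-5-methylbenzaldehyde; 6 Meldrum's acid
Product: 10 3-[3-acetyl-2,4,6-tris(benzyloxy)-5-methylphenyl]propanoic acid, via arylidene Meldrum's acid 7 (not isolated), via arylmethyl Meldrum's acid 8 (not isolated), via arylmethylmalonic acid 9 (not isolated)
Conditions: HCO2H–Et3N (5:2), 95–100 °C
Reagents that add atoms: water, O (formed in the condensation and taken up again in the ring opening)
Why: One-pot Knoevenagel condensation, formate hydride transfer to the arylidene Meldrum's acid, ring hydrolysis and decarboxylation, a known direct conversion of ArCHO into ArCH2CH2CO2H that leaves the hindered acetyl ketone and the benzyl ethers alone.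

Step 5
Reactants: 10 3-[3-acetyl-2,4,6-tris(benzyloxy)-5-methylphenyl]propanoic acid; 11 ethoxyacetylene
Product: 14 4-{[3-acetyl-2,4,6-tris(benzyloxy)-5-methylphenyl]methyl}-3-ethoxycyclobut-2-en-1-one (racemic), via acid chloride 12 (not isolated), via aldoketene 13 (not isolated)
Conditions: (COCl)2, cat. DMF, CH2Cl2, 0 °C to rt, evaporate; then slow addition to ethoxyacetylene (excess), Et3N, CH2Cl2, 0 °C to rt
Reagents that add atoms: none
Why: Dehydrochlorination of the acid chloride gives the aldoketene, which is trapped in situ by the ynol ether in a [2+2] cycloaddition whose regiochemistry (nucleophilic CH terminus of the alkyne onto the ketene carbonyl carbon) gives the 3-ethoxy-4-substituted cyclobutenone.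

Step 6
Reactants: 14 4-{[3-acetyl-2,4,6-tris(benzyloxy)-5-methylphenyl]methyl}-3-ethoxycyclobut-2-en-1-one
Product: 15 2-{[3-acetyl-2,4,6-tris(benzyloxy)-5-methylphenyl]methyl}-3-hydroxycyclobut-2-en-1-one
Conditions: 2 M aq. HCl, THF, 0 °C to rt
Reagents that add atoms: water, O
Why: Acid hydrolysis of the vinylogous ester gives the 2-substituted cyclobutane-1,3-dione, which rests as the symmetrical enol, so that the arylmethyl group now sits on the enone α-carbon and the stereocentre is gone.

Step 7
Reactants: 15 2-{[3-acetyl-2,4,6-tris(benzyloxy)-5-methylphenyl]methyl}-3-hydroxycyclobut-2-en-1-one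
Product: 16 2-{[3-acetyl-2,4,6-tris(benzyloxy)-5-methylphenyl]methyl}-3-(benzyloxy)cyclobut-2-en-1-one
Conditions: BnOH, PPh3, DIAD, THF, 0 °C to rt
Reagents that add atoms: benzyl alcohol, OCc1ccccc1
Why: Mitsunobu O-alkylation of a strongly acidic enol (a vinylogous acid) under neutral conditions at room temperature, the two oxygens of the dione being equivalent so that only one enol ether can form.

Step 8
Reactants: 17 2-chloro-1,1-dimethoxyethane
Product: 19 1-methoxypropyne, via sodium methoxyacetylide 18 (not isolated)
Conditions: NaNH2 (3 equiv), liq. NH3, −33 °C; then MeI; distillation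
Reagents that add atoms: iodomethane, CI
Why: Twofold elimination and deprotonation by NaNH2 give the sodium alkoxyacetylide, which is C-methylated by iodomethane in liquid ammonia (the standard preparation of 1-alkoxy-1-alkynes from chloroacetaldehyde acetals).

Step 9
Reactants: 16 2-{[3-acetyl-2,4,6-tris(benzyloxy)-5-methylphenyl]methyl}-3-(benzyloxy)cyclobut-2-en-1-one; 19 1-methoxypropyne
Product: 24 1-[2,4,6-tris(benzyloxy)-3-{[6-(benzyloxy)-4-hydroxy-2-methoxy-3-methylphenyl]methyl}-5-methylphenyl]ethan-1-one, via vinylketene 20 (not isolated), via vinylcyclobutenone 21 (not isolated), via dienylketene 22 (not isolated), via cyclohexadienone 23 (not isolated)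
Conditions: 19 (3 equiv), toluene, sealed tube, 110–130 °C; then K2CO3, MeOH, rt
Reagents that add atoms: none
Why: Heating opens the cyclobutenone by 4π electrocyclic ring opening to vinylketene 20, which adds the ynol ether in a [2+2] cycloaddition to give 4-vinylcyclobutenone 21; a second 4π opening gives dienylketene 22, ring A closes by thermal 6π electrocyclisation to cyclohexadienone 23, and tautomerisation gives the phenol. This is the Danheiser benzannulation of a cyclobutenone with an alkoxyalkyne, here with a 3-alkoxy-2-alkylcyclobutenone; the new bonds are ring A C2–C3 and C4–C5, and the C1–C2 bond broken in the first opening is re-formed in the 6π closure. No stereocentre is created, and the quaternary centre of 21 disappears on ring opening. The step needs regiocontrol in the [2+2] addition, which the polarisation of the ynol ether supplies: its methyl-bearing carbon is the nucleophilic terminus and bonds to the ketene carbonyl carbon, so Me ends up next to the new hydroxyl (C2–OH, C3–Me) and OMe next to the bridge carbon (C4–OMe, C5–CH2Ar), with the benzyloxy group at C6 and hydrogen at C1. A methyl ynol ether cannot lose an alkene by retro-ene fragmentation at this temperature, the excess of alkyne keeps the ketene from oligomerising, and the carbonate–methanol treatment cleaves any aryl ester formed from the product phenol and ketene 20.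

Step 10
Reactants: 24 1-[2,4,6-tris(benzyloxy)-3-{[6-(benzyloxy)-4-hydroxy-2-methoxy-3-methylphenyl]methyl}-5-methylphenyl]ethan-1-one
Product: 25 1-[2,4,6-tris(benzyloxy)-3-{[4,6-bis(benzyloxy)-2-methoxy-3-methylphenyl]methyl}-5-methylphenyl]ethan-1-one
Conditions: BnBr, K2CO3, DMF, rt to 50 °C
Reagents that add atoms: benzyl bromide, BrCc1ccccc1
Why: Williamson etherification of the one free phenol, so that the mixed anhydride of the next step meets no hydroxyl that it would esterify and deactivate; the extra benzyl group leaves in the final hydrogenolysis.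

Step 11
Reactants: 25 1-[2,4,6-tris(benzyloxy)-3-{[4,6-bis(benzyloxy)-2-methoxy-3-methylphenyl]methyl}-5-methylphenyl]ethan-1-one
Product: 26 1-[3-{[3-acetyl-2,4,6-tris(benzyloxy)-5-methylphenyl]methyl}-2,6-bis(benzyloxy)-4-methoxy-5-methylphenyl]butan-1-one
Conditions: PrCO2H, (CF3CO)2O, cat. H3PO4, CH2Cl2, 0 °C to rt
Reagents that add atoms: butyric acid, CCCC(=O)O
Why: Friedel–Crafts acylation by the butyric trifluoroacetic mixed anhydride at the only unsubstituted carbon of ring A (two ortho benzyloxy groups, para methoxy), ring B having no free position; these protic conditions are chosen because BF3- or AlCl3-type Lewis acids would strip benzyl ethers.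

Step 12
Reactants: 26 1-[3-{[3-acetyl-2,4,6-tris(benzyloxy)-5-methylphenyl]methyl}-2,6-bis(benzyloxy)-4-methoxy-5-methylphenyl]butan-1-one
Product: 27 1-{3-[(3-acetyl-2,4,6-trihydroxy-5-methylphenyl)methyl]-2,6-dihydroxy-4-methoxy-5-methylphenyl}butan-1-one (target)
Conditions: H2 (1 atm), 10% Pd/C, EtOAc/MeOH, rt
Reagents that add atoms: none
Why: Catalytic hydrogenolysis of the five aryl benzyl ethers, under which the methyl ether, the diarylmethane bridge and the two aryl ketones (hydrogen-bonded to ortho hydroxyls once unmasked) should persist.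

**Compound list**

1 | 2-methylphloroglucinol (2-methylbenzene-1,3,5-triol) | Cc1c(O)cc(O)cc1O | starting material
2 | 1-(2,4,6-trihydroxy-3-methylphenyl)ethan-1-one | CC(=O)c1c(O)cc(O)c(C)c1O | intermediate
3 | 1-{3-[chloro(methoxy)methyl]-2,4,6-trihydroxy-5-methylphenyl}ethan-1-one (racemic) | COC(Cl)c1c(O)c(C)c(O)c(C(C)=O)c1O | intermediate (not isolated)
4 | 3-acetyl-2,4,6-trihydroxy-5-methylbenzaldehyde | O=Cc1c(O)c(C)c(O)c(C(C)=O)c1O | intermediate
5 | 3-acetyl-2,4,6-tris(benzyloxy)-5-methylbenzaldehyde | O=Cc1c(OCc2ccccc2)c(C)c(OCc2ccccc2)c(C(C)=O)c1OCc1ccccc1 | intermediate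
6 | Meldrum's acid (2,2-dimethyl-1,3-dioxane-4,6-dione) | CC1(C)OC(=O)CC(=O)O1 | starting material
7 | 5-{[3-acetyl-2,4,6-tris(benzyloxy)-5-methylphenyl]methylidene}-2,2-dimethyl-1,3-dioxane-4,6-dione | CC1(C)OC(=O)C(=Cc2c(OCc3ccccc3)c(C)c(OCc3ccccc3)c(C(C)=O)c2OCc2ccccc2)C(=O)O1 | intermediate (not isolated)
8 | 5-{[3-acetyl-2,4,6-tris(benzyloxy)-5-methylphenyl]methyl}-2,2-dimethyl-1,3-dioxane-4,6-dione | CC1(C)OC(=O)C(Cc2c(OCc3ccccc3)c(C)c(OCc3ccccc3)c(C(C)=O)c2OCc2ccccc2)C(=O)O1 | intermediate (not isolated)
9 | 2-{[3-acetyl-2,4,6-tris(benzyloxy)-5-methylphenyl]methyl}propanedioic acid | OC(=O)C(C(=O)O)Cc1c(OCc2ccccc2)c(C)c(OCc2ccccc2)c(C(C)=O)c1OCc1ccccc1 | intermediate (not isolated)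
10 | 3-[3-acetyl-2,4,6-tris(benzyloxy)-5-methylphenyl]propanoic acid | OC(=O)CCc1c(OCc2ccccc2)c(C)c(OCc2ccccc2)c(C(C)=O)c1OCc1ccccc1 | intermediate
11 | ethoxyacetylene (ethoxyethyne) | CCOC#C | starting material
12 | 3-[3-acetyl-2,4,6-tris(benzyloxy)-5-methylphenyl]propanoyl chloride | ClC(=O)CCc1c(OCc2ccccc2)c(C)c(OCc2ccccc2)c(C(C)=O)c1OCc1ccccc1 | intermediate (not isolated)
13 | 4-[3-acetyl-2,4,6-tris(benzyloxy)-5-methylphenyl]but-1-en-1-one (aldoketene) | O=C=CCc1c(OCc2ccccc2)c(C)c(OCc2ccccc2)c(C(C)=O)c1OCc1ccccc1 | intermediate (not isolated)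
14 | 4-{[3-acetyl-2,4,6-tris(benzyloxy)-5-methylphenyl]methyl}-3-ethoxycyclobut-2-en-1-one (racemic) | CCOC1=CC(=O)C1Cc1c(OCc2ccccc2)c(C)c(OCc2ccccc2)c(C(C)=O)c1OCc1ccccc1 | intermediate
15 | 2-{[3-acetyl-2,4,6-tris(benzyloxy)-5-methylphenyl]methyl}-3-hydroxycyclobut-2-en-1-one | O=C1CC(O)=C1Cc1c(OCc2ccccc2)c(C)c(OCc2ccccc2)c(C(C)=O)c1OCc1ccccc1 | intermediate
16 | 2-{[3-acetyl-2,4,6-tris(benzyloxy)-5-methylphenyl]methyl}-3-(benzyloxy)cyclobut-2-en-1-one | O=C1CC(OCc2ccccc2)=C1Cc1c(OCc2ccccc2)c(C)c(OCc2ccccc2)c(C(C)=O)c1OCc1ccccc1 | intermediate (key-step precursor)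
17 | 2-chloro-1,1-dimethoxyethane | COC(CCl)OC | starting material
18 | sodium methoxyacetylide | COC#[C-].[Na+] | intermediate (not isolated)
19 | 1-methoxypropyne (1-methoxyprop-1-yne) | CC#COC | intermediate
20 | 2-{[3-acetyl-2,4,6-tris(benzyloxy)-5-methylphenyl]methyl}-3-(benzyloxy)buta-1,3-dien-1-one | C=C(OCc1ccccc1)C(=C=O)Cc1c(OCc2ccccc2)c(C)c(OCc2ccccc2)c(C(C)=O)c1OCc1ccccc1 | intermediate (not isolated)
21 | 4-{[3-acetyl-2,4,6-tris(benzyloxy)-5-methylphenyl]methyl}-4-[1-(benzyloxy)ethenyl]-3-methoxy-2-methylcyclobut-2-en-1-one (racemic) | O=C1C(C)=C(OC)C1(C(OCc1ccccc1)=C)Cc1c(OCc2ccccc2)c(C)c(OCc2ccccc2)c(C(C)=O)c1OCc1ccccc1 | intermediate (not isolated)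
22 | (3E)-4-{[3-acetyl-2,4,6-tris(benzyloxy)-5-methylphenyl]methyl}-5-(benzyloxy)-3-methoxy-2-methylhexa-1,3,5-trien-1-one (ketene carbon and benzyloxyvinyl group cis) | O=C=C(C)/C(OC)=C(\C(OCc1ccccc1)=C)Cc1c(OCc2ccccc2)c(C)c(OCc2ccccc2)c(C(C)=O)c1OCc1ccccc1 | intermediate (not isolated)
23 | 4-{[3-acetyl-2,4,6-tris(benzyloxy)-5-methylphenyl]methyl}-5-(benzyloxy)-3-methoxy-2-methylcyclohexa-2,4-dien-1-one | O=C1CC(OCc2ccccc2)=C(Cc2c(OCc3ccccc3)c(C)c(OCc3ccccc3)c(C(C)=O)c2OCc2ccccc2)C(OC)=C1C | intermediate (not isolated)
24 | 1-[2,4,6-tris(benzyloxy)-3-{[6-(benzyloxy)-4-hydroxy-2-methoxy-3-methylphenyl]methyl}-5-methylphenyl]ethan-1-one | Oc1cc(OCc2ccccc2)c(Cc2c(OCc3ccccc3)c(C)c(OCc3ccccc3)c(C(C)=O)c2OCc2ccccc2)c(OC)c1C | intermediate (key-step product)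
25 | 1-[2,4,6-tris(benzyloxy)-3-{[4,6-bis(benzyloxy)-2-methoxy-3-methylphenyl]methyl}-5-methylphenyl]ethan-1-one | Cc1c(OCc2ccccc2)cc(OCc2ccccc2)c(Cc2c(OCc3ccccc3)c(C)c(OCc3ccccc3)c(C(C)=O)c2OCc2ccccc2)c1OC | intermediate
26 | 1-[3-{[3-acetyl-2,4,6-tris(benzyloxy)-5-methylphenyl]methyl}-2,6-bis(benzyloxy)-4-methoxy-5-methylphenyl]butan-1-one | CCCC(=O)c1c(OCc2ccccc2)c(C)c(OC)c(Cc2c(OCc3ccccc3)c(C)c(OCc3ccccc3)c(C(C)=O)c2OCc2ccccc2)c1OCc1ccccc1 | intermediate
27 | 1-{3-[(3-acetyl-2,4,6-trihydroxy-5-methylphenyl)methyl]-2,6-dihydroxy-4-methoxy-5-methylphenyl}butan-1-one | CCCC(=O)c1c(O)c(C)c(OC)c(Cc2c(O)c(C)c(O)c(C(C)=O)c2O)c1O | target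

**Step count and risk**

Total: 12 steps. Longest linear sequence: 11 steps (steps 1–7 and 9–12, from 1 to 27); step 8 is a one-step side branch.

Steps most likely to fail:

1. Step 9 (benzannulation). The 3-alkoxy group stabilises the cyclobutenone as a vinylogous ester, so the first ring opening may be slow enough for ketene oligomerisation or decomposition to outrun the cycloaddition. The [2+2] addition also has to take place at a fully substituted ketene carbon next to the bulky ring B.
 Fallback: ring A is not built but taken as an arene, and the two rings are joined at the bridge by Mannich/ortho-quinone methide chemistry. This sets out from 1 and uses 2. Compound 1 is C-butyrylated (butyryl chloride, AlCl3) to 1-(2,4,6-trihydroxy-3-methylphenyl)butan-1-one F1. One equivalent of Me2SO4 with K2CO3 in acetone methylates the para hydroxyl, the most acidic one and the only one never hydrogen-bonded to the ketone, to give 1-(2,6-dihydroxy-4-methoxy-3-methylphenyl)butan-1-one F2; isomeric ethers would have to be separated. Dimethylmethyleneiminium iodide then aminomethylates the single free ring carbon to give 1-{3-[(dimethylamino)methyl]-2,6-dihydroxy-4-methoxy-5-methylphenyl}butan-1-one F3. Heating F3 with an excess of 2 in dioxane should expel dimethylamine, and the ortho-quinone methide is captured by the one free ring carbon of 2, which comes back to the route at 27. Neither partner can homocouple, since F3 has no free ring carbon and 2 has no CH2 source.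

2. Step 5 (ketene–ethoxyacetylene cycloaddition). The aldoketene may dimerise or oligomerise faster than it is intercepted, and the hindered acid chloride may be dehydrochlorinated only slowly.
 Fallback: the side chain is attached to a preformed four-membered ring. This sets out from aldehyde 5 and ethoxyacetylene 11. Ketene and 11 give 3-ethoxycyclobut-2-en-1-one F4 (the parent case of this cycloaddition), and cold aqueous acid hydrolyses it to cyclobutane-1,3-dione F5. F5, aldehyde 5, Hantzsch ester and catalytic L-proline in CH2Cl2 then undergo a Knoevenagel condensation with in situ conjugate reduction (three-component reductive alkylation of a cyclic 1,3-dione). This comes back to the route at 15 and bypasses steps 4 to 6. It is kept as the fallback because this reductive alkylation is established for five- and six-membered diones but less so for the labile four-membered one.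

3. Step 11 (C-butyrylation). Acid may remove or shift benzyl groups before the hindered C1 position, flanked by two benzyloxy groups, is acylated, or the acylation may simply be sluggish.
 Fallback: the order of the last two operations is reversed. This sets out from 25. Hydrogenolysis (H2, 10% Pd/C, EtOAc/MeOH) gives 1-{3-[(2,4-dihydroxy-6-methoxy-5-methylphenyl)methyl]-2,4,6-trihydroxy-5-methylphenyl}ethan-1-one F6. The free resorcinol ring of F6 is then acylated at its only open carbon with butyric acid and BF3·OEt2 (the classical acylphloroglucinol acylation, kept short and mild to limit acid-induced exchange at the methylene bridge). This comes back to the route at 27.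

**Further compounds**

F1 | step 9 | 1-(2,4,6-trihydroxy-3-methylphenyl)butan-1-one | CCCC(=O)c1c(O)cc(O)c(C)c1O
F2 | step 9 | 1-(2,6-dihydroxy-4-methoxy-3-methylphenyl)butan-1-one | CCCC(=O)c1c(O)cc(OC)c(C)c1O
F3 | step 9 | 1-{3-[(dimethylamino)methyl]-2,6-dihydroxy-4-methoxy-5-methylphenyl}butan-1-one | CCCC(=O)c1c(O)c(CN(C)C)c(OC)c(C)c1O
F4 | step 5 | 3-ethoxycyclobut-2-en-1-one | CCOC1=CC(=O)C1
F5 | step 5 | cyclobutane-1,3-dione | O=C1CC(=O)C1
F6 | step 11 | 1-{3-[(2,4-dihydroxy-6-methoxy-5-methylphenyl)methyl]-2,4,6-trihydroxy-5-methylphenyl}ethan-1-one | CC(=O)c1c(O)c(C)c(O)c(Cc2c(O)cc(O)c(C)c2OC)c1O
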